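**Plan**

- Retrosynthesis: the two ring A silyl ethers are cut first. Then both bonds at the alpha carbon, C(alpha)–OH and C(alpha)–C(beta), are cut in one operation, giving a ring A diazoketone, water and a ring B para-quinone methide (from 4-hydroxy-3-prenylbenzyl alcohol). Ring A goes back to 4,6-dibromoresorcinol, ring B to 4-hydroxybenzaldehyde, both prenyl groups to prenyl bromide.
- Enabling feature: the alpha carbon bears a hydroxyl and is attached to the ring A aryl ketone carbonyl (a carbene carbon that has captured water). The beta carbon is a benzylic CH2 para to the ring B phenol oxygen (the exocyclic carbon of a para-quinone methide).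
- Forward order: ring A is built by two bromine–lithium exchanges (prenyl, then acetyl), a MOM-to-triisopropylsilyl exchange and diazo transfer. Ring B is built by C-prenylation and reduction. The three-carbon chain is joined in one three-component step, then the silyl ethers are removed. No ring is formed at any stage.
- Stereochemistry: the only stereocentre, C(alpha) (R), is set in the three-component step by a chiral BINOL-derived phosphoric acid and is kept through a buffered desilylation.
- Protecting groups: MOM ethers serve the aryllithium steps. Triisopropylsilyl ethers are used on the diazoketone because an ortho acetal oxygen would capture the carbene intramolecularly and be lost as a coumaranone.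

Key step: step 9

Assumption: one enantiomer of TRIP, 3,3'-bis(2,4,6-triisopropylphenyl)-1,1'-binaphthyl-2,2'-diyl hydrogen phosphate, is taken to deliver the (R)-ketol; the sense of induction is not assigned in advance.

**Route**

Step 1
Reactants: 1 4,6-dibromoresorcinol (4,6-dibromobenzene-1,3-diol)
Product: 2 1,5-dibromo-2,4-bis(methoxymethoxy)benzene
Conditions: MOMCl (2.5 equiv), i-Pr2NEt (3 equiv), CH2Cl2, 0 °C to rt
Reagents that add atoms: chloromethyl methyl ether (MOMCl), COCCl
Why: Base-mediated O-alkylation (Williamson-type etherification) of both acidic bromophenol hydroxyls should be clean, and the MOM ethers later stabilise the ortho-aryllithiums by chelation.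

Step 2
Reactants: 2 1,5-dibromo-2,4-bis(methoxymethoxy)benzene; 3 prenyl bromide (1-bromo-3-methylbut-2-ene)
Product: 5 1-bromo-2,4-bis(methoxymethoxy)-5-(3-methylbut-2-enyl)benzene, via aryllithium 4 (not isolated)
Conditions: n-BuLi (1.0 equiv), THF, −78 °C; then CuBr·SMe2 (10 mol%), 3 (1.2 equiv), −78 to 0 °C
Reagents that add atoms: none
Why: Bromine–lithium exchange should stop after one bromine because the first aryllithium deactivates the ring towards a second exchange, and copper-catalysed allylic substitution at the primary carbon of 3 (SN2 mode) should give the linear prenyl arene.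

Step 3
Reactants: 5 1-bromo-2,4-bis(methoxymethoxy)-5-(3-methylbut-2-enyl)benzene
Product: 8 1-[2,4-bis(methoxymethoxy)-5-(3-methylbut-2-enyl)phenyl]ethanone, via aryllithium 6 (not isolated), via tetrahedral adduct 7 (not isolated)
Conditions: n-BuLi (1.05 equiv), THF, −78 °C; then MeC(O)N(OMe)Me (1.5 equiv), −78 to 0 °C; H2O quench
Reagents that add atoms: N-methoxy-N-methylacetamide, CC(=O)N(C)OC
Why: Weinreb ketone synthesis, in which the second bromine–lithium exchange is faster than deprotonation of the prenyl CH2 at −78 °C and the chelated adduct 7 survives until the quench, so no tertiary alcohol should form.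

Step 4
Reactants: 8 1-[2,4-bis(methoxymethoxy)-5-(3-methylbut-2-enyl)phenyl]ethanone
Product: 9 1-[2,4-dihydroxy-5-(3-methylbut-2-enyl)phenyl]ethanone
Conditions: HCl (1 M) in MeOH, 25 to 40 °C
Reagents that add atoms: none
Why: Acid-catalysed acetal exchange with methanol (MOM ether cleavage) should free both phenols, and dilute acid at moderate temperature should not add the neighbouring phenol to the prenyl alkene, as is usual for MOM-protected prenylated aryl ketones.

Step 5
Reactants: 9 1-[2,4-dihydroxy-5-(3-methylbut-2-enyl)phenyl]ethanone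
Product: 10 1-[5-(3-methylbut-2-enyl)-2,4-bis(triisopropylsilyloxy)phenyl]ethanone
Conditions: TIPSCl (2.6 equiv), imidazole (5 equiv), DMAP (10 mol%), DMF, rt to 50 °C
Reagents that add atoms: chlorotriisopropylsilane (TIPSCl), CC(C)[Si](Cl)(C(C)C)C(C)C
Why: Imidazole-promoted silylation of phenols should cap both oxygens, the hydrogen-bonded 2-hydroxyl reacting last and needing the excess reagent and gentle warming.

Step 6
Reactants: 10 1-[5-(3-methylbut-2-enyl)-2,4-bis(triisopropylsilyloxy)phenyl]ethanone
Product: 13 2-diazo-1-[5-(3-methylbut-2-enyl)-2,4-bis(triisopropylsilyloxy)phenyl]ethanone, via lithium enolate 11 (not isolated), via trifluoroacetyl ketone 12 (not isolated)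
Conditions: LiN(SiMe3)2 (1.1 equiv), THF, −78 °C; CF3CO2CH2CF3 (1.2 equiv), −78 °C; cold 1 M aq. HCl wash, crude 12 used directly; then 4-acetamidobenzenesulfonyl azide (1.5 equiv), Et3N (1.5 equiv), H2O (1 equiv), MeCN, rt
Reagents that add atoms: 4-acetamidobenzenesulfonyl azide, CC(=O)Nc1ccc(cc1)S(=O)(=O)N=[N+]=[N-]
Why: Detrifluoroacetylative diazo transfer (a Regitz-type deacylative diazo transfer), in which the kinetic enolate 11 is C-acylated within minutes at −78 °C and the activated diketone 12 takes the diazo group from the sulfonyl azide with loss of the trifluoroacetyl group, under conditions that aryl triisopropylsilyl ethers and the prenyl group tolerate.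

Step 7
Reactants: 14 4-hydroxybenzaldehyde; 3 prenyl bromide (1-bromo-3-methylbut-2-ene)
Product: 15 4-hydroxy-3-(3-methylbut-2-enyl)benzaldehyde
Conditions: KOH (10% aq., 1.1 equiv), 3 (1.0 equiv), 0 °C to rt; then dilute HCl to pH 5, chromatography
Reagents that add atoms: none
Why: Nuclear C-alkylation of an ambident phenoxide, in which water hydrogen-bonds the phenoxide oxygen so that SN2 attack through the ortho carbon (para is blocked by the formyl group) competes with O-alkylation; conversion is expected to be modest, but the O-prenyl ether and unchanged 14 should separate easily.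

Step 8
Reactants: 15 4-hydroxy-3-(3-methylbut-2-enyl)benzaldehyde
Product: 16 4-(hydroxymethyl)-2-(3-methylbut-2-enyl)phenol
Conditions: NaBH4 (1.0 equiv), MeOH, 0 °C; pH 7 phosphate buffer work-up
Reagents that add atoms: none
Why: Borohydride reduction of the aldehyde leaves the alkene untouched, and a cold, neutral work-up should keep the para-hydroxybenzylic alcohol from ionising prematurely.

Step 9
Reactants: 13 2-diazo-1-[5-(3-methylbut-2-enyl)-2,4-bis(triisopropylsilyloxy)phenyl]ethanone; 16 4-(hydroxymethyl)-2-(3-methylbut-2-enyl)phenol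
Product: 19 (2R)-2-hydroxy-3-[4-hydroxy-3-(3-methylbut-2-enyl)phenyl]-1-[5-(3-methylbut-2-enyl)-2,4-bis(triisopropylsilyloxy)phenyl]propan-1-one, via quinone methide 17 (not isolated), via enediol 18 (not isolated)
Conditions: Rh2(OAc)4 (2 mol%), TRIP (10 mol%, enantiomer chosen for (2R)-19), H2O (5 equiv), CH2Cl2 (0.05 M), 25 °C; 13 (1.4 equiv) added over 4 h by syringe pump to 16 (1.0 equiv)
Reagents that add atoms: water, O
Why: Proposed new method: Rh2(OAc)4 converts diazoketone 13 into an acceptor carbene that water captures to give a protic oxonium ylide (drawn as its enediol form 18), while the phosphoric acid ionises the para-hydroxybenzylic alcohol 16 to the para-quinone methide 17 and hydrogen-bonds both the enol O–H and the quinone methide carbonyl, so that the ylide carbon should add 1,6 to the exocyclic methylene before the 1,2-proton shift, forming the C(alpha)–O and C(alpha)–C(beta) bonds and rearomatising ring B. The closest known reaction type is the Rh2(OAc)4 and chiral phosphoric acid co-catalysed three-component trapping of protic oxonium ylides (from diazo carbonyl compounds with water or alcohols) by imines and by aryl-substituted para-quinone methides; an unsubstituted quinone methide made in place from a primary benzylic alcohol has not been used in it. No ring is closed. The single new stereocentre is set under catalyst control by the chiral phosphate, which differentiates the two faces of the enol carbon in the doubly hydrogen-bonded transition state. The step needs water capture and 1,6-trapping to win over the 1,2-proton shift, O–H insertion into the phenol or benzylic hydroxyl, prenyl cyclopropanation, phenol alkylation by 17 and capture of the carbene by the ortho oxygen of ring A; excess water, slow addition of 13, high dilution, the poor reactivity of trisubstituted alkenes towards acceptor carbenes and the hindered, weakly basic silyl ether oxygens (the reason MOM ethers are not carried into this step) are meant to secure this. Capture of the carbene by the benzylic hydroxyl of 16 need not be a dead end, because that ylide can expel 17 and feed the same enol and quinone methide pair.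

Step 10
Reactants: 19 (2R)-2-hydroxy-3-[4-hydroxy-3-(3-methylbut-2-enyl)phenyl]-1-[5-(3-methylbut-2-enyl)-2,4-bis(triisopropylsilyloxy)phenyl]propan-1-one
Product: 20 Kanzonol Y, (2R)-1-[2,4-dihydroxy-5-(3-methylbut-2-enyl)phenyl]-2-hydroxy-3-[4-hydroxy-3-(3-methylbut-2-enyl)phenyl]propan-1-one
Conditions: Bu4NF (2.5 equiv), AcOH (2.5 equiv), THF, 0 °C
Reagents that add atoms: none
Why: Fluoride-induced cleavage of the two aryl silyl ethers (desilylation driven by the Si–F bond) is fast for phenoxide leaving groups, and the acetic acid buffer should prevent enolisation of the alpha-ketol, so the stereocentre and both prenyl groups should survive.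

**Compound list**

1 | 4,6-dibromoresorcinol (4,6-dibromobenzene-1,3-diol) | Oc1cc(O)c(Br)cc1Br | starting material
2 | 1,5-dibromo-2,4-bis(methoxymethoxy)benzene | COCOc1cc(OCOC)c(Br)cc1Br | intermediate
3 | prenyl bromide (1-bromo-3-methylbut-2-ene) | CC(C)=CCBr | starting material
4 | [5-bromo-2,4-bis(methoxymethoxy)phenyl]lithium, formed in place | [Li]c1cc(Br)c(OCOC)cc1OCOC | intermediate
5 | 1-bromo-2,4-bis(methoxymethoxy)-5-(3-methylbut-2-enyl)benzene | COCOc1cc(OCOC)c(CC=C(C)C)cc1Br | intermediate
6 | [2,4-bis(methoxymethoxy)-5-(3-methylbut-2-enyl)phenyl]lithium, formed in place | [Li]c1cc(CC=C(C)C)c(OCOC)cc1OCOC | intermediate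
7 | lithium 1-[2,4-bis(methoxymethoxy)-5-(3-methylbut-2-enyl)phenyl]-1-[methoxy(methyl)amino]ethanolate, formed in place | [Li]OC(C)(N(C)OC)c1cc(CC=C(C)C)c(OCOC)cc1OCOC | intermediate
8 | 1-[2,4-bis(methoxymethoxy)-5-(3-methylbut-2-enyl)phenyl]ethanone | CC(=O)c1cc(CC=C(C)C)c(OCOC)cc1OCOC | intermediate
9 | 1-[2,4-dihydroxy-5-(3-methylbut-2-enyl)phenyl]ethanone | CC(=O)c1cc(CC=C(C)C)c(O)cc1O | intermediate
10 | 1-[5-(3-methylbut-2-enyl)-2,4-bis(triisopropylsilyloxy)phenyl]ethanone | CC(=O)c1cc(CC=C(C)C)c(O[Si](C(C)C)(C(C)C)C(C)C)cc1O[Si](C(C)C)(C(C)C)C(C)C | intermediate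
11 | lithium 1-[5-(3-methylbut-2-enyl)-2,4-bis(triisopropylsilyloxy)phenyl]ethenolate, formed in place | [Li]OC(=C)c1cc(CC=C(C)C)c(O[Si](C(C)C)(C(C)C)C(C)C)cc1O[Si](C(C)C)(C(C)C)C(C)C | intermediate
12 | 4,4,4-trifluoro-1-[5-(3-methylbut-2-enyl)-2,4-bis(triisopropylsilyloxy)phenyl]butane-1,3-dione, used crude | O=C(CC(=O)C(F)(F)F)c1cc(CC=C(C)C)c(O[Si](C(C)C)(C(C)C)C(C)C)cc1O[Si](C(C)C)(C(C)C)C(C)C | intermediate
13 | 2-diazo-1-[5-(3-methylbut-2-enyl)-2,4-bis(triisopropylsilyloxy)phenyl]ethanone | [N-]=[N+]=CC(=O)c1cc(CC=C(C)C)c(O[Si](C(C)C)(C(C)C)C(C)C)cc1O[Si](C(C)C)(C(C)C)C(C)C | intermediate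
14 | 4-hydroxybenzaldehyde | O=Cc1ccc(O)cc1 | starting material
15 | 4-hydroxy-3-(3-methylbut-2-enyl)benzaldehyde | CC(C)=CCc1cc(C=O)ccc1O | intermediate
16 | 4-(hydroxymethyl)-2-(3-methylbut-2-enyl)phenol | CC(C)=CCc1cc(CO)ccc1O | intermediate
17 | 4-methylidene-2-(3-methylbut-2-enyl)cyclohexa-2,5-dien-1-one (ring B para-quinone methide), formed in place | C=C1C=CC(=O)C(CC=C(C)C)=C1 | intermediate
18 | 1-[5-(3-methylbut-2-enyl)-2,4-bis(triisopropylsilyloxy)phenyl]ethene-1,2-diol (enediol form of the rhodium-associated water oxonium ylide; alkene geometry not defined), formed in place | OC=C(O)c1cc(CC=C(C)C)c(O[Si](C(C)C)(C(C)C)C(C)C)cc1O[Si](C(C)C)(C(C)C)C(C)C | intermediate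
19 | (2R)-2-hydroxy-3-[4-hydroxy-3-(3-methylbut-2-enyl)phenyl]-1-[5-(3-methylbut-2-enyl)-2,4-bis(triisopropylsilyloxy)phenyl]propan-1-one | CC(C)=CCc1cc(C[C@@H](O)C(=O)c2cc(CC=C(C)C)c(O[Si](C(C)C)(C(C)C)C(C)C)cc2O[Si](C(C)C)(C(C)C)C(C)C)ccc1O | intermediate
20 | Kanzonol Y, (2R)-1-[2,4-dihydroxy-5-(3-methylbut-2-enyl)phenyl]-2-hydroxy-3-[4-hydroxy-3-(3-methylbut-2-enyl)phenyl]propan-1-one | CC(C)=CCc1cc(C[C@@H](O)C(=O)c2cc(CC=C(C)C)c(O)cc2O)ccc1O | target

**Count**

Total steps: 10. Longest linear sequence: 8 steps (steps 1 to 6, 9 and 10, from 4,6-dibromoresorcinol); the ring B branch has 2 steps (7 and 8).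

**Steps most likely to fail**

1. Step 9 (proposed new method). The 1,2-proton shift of the ylide, or O–H insertion into the phenol and the benzylic hydroxyl, may outrun carbon–carbon bond formation. Ionisation of the primary benzylic alcohol may be too slow at 25 °C, or the quinone methide may be consumed by phenol alkylation (oligomerisation). Facial discrimination by the phosphate may be low.
   Fallback, using only known reactions: it sets out from ketone 8 and aldehyde 15 and rejoins the route at 20. Aldehyde 15 is protected with MOMCl and i-Pr2NEt to give 4-(methoxymethoxy)-3-(3-methylbut-2-enyl)benzaldehyde F1. Claisen–Schmidt condensation of F1 with 8 (KOH, EtOH, rt) should give (E)-1-[2,4-bis(methoxymethoxy)-5-(3-methylbut-2-enyl)phenyl]-3-[4-(methoxymethoxy)-3-(3-methylbut-2-enyl)phenyl]prop-2-en-1-one F2. Conjugate reduction with Stryker's reagent [(Ph3P)CuH]6 and a silane in toluene spares the prenyl groups and gives the dihydrochalcone 1-[2,4-bis(methoxymethoxy)-5-(3-methylbut-2-enyl)phenyl]-3-[4-(methoxymethoxy)-3-(3-methylbut-2-enyl)phenyl]propan-1-one F3. KN(SiMe3)2 in THF at −78 °C forms the potassium (Z)-enolate of the dihydrochalcone F4. Davis oxidation of F4 with the enantiomer of (camphorsulfonyl)oxaziridine that delivers the (R)-ketol gives (2R)-1-[2,4-bis(methoxymethoxy)-5-(3-methylbut-2-enyl)phenyl]-2-hydroxy-3-[4-(methoxymethoxy)-3-(3-methylbut-2-enyl)phenyl]propan-1-one F5, the stereocentre now being set by the reagent. Dilute HCl in MeOH then removes the three MOM groups to give 20.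

2. Step 6. The ortho silyl group may transfer from the phenolic oxygen to the enolate oxygen before acylation, or trifluoroacetylation may occur on oxygen instead of carbon, so that diazo transfer gives no diazoketone.
   Fallback without a metal enolate: it sets out from 10 and rejoins at 13. Ketone 10 is condensed with Bredereck's reagent, t-BuOCH(NMe2)2, in toluene at 60 °C to give the enaminone (E)-3-(dimethylamino)-1-[5-(3-methylbut-2-enyl)-2,4-bis(triisopropylsilyloxy)phenyl]prop-2-en-1-one F6. Tosyl azide in MeCN at rt then adds across the enamine double bond and the triazoline fragments (deformylative diazo transfer to an enaminone), giving 13.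

3. Step 7. O-alkylation and double alkylation of the phenoxide may dominate over ortho C-alkylation, leaving too little of the C-prenyl aldehyde.
   Fallback that forms the aryl–carbon bond by a sigmatropic shift: it sets out from 14 and rejoins at 15. Phenol 14 is O-alkylated with 3-chloro-3-methylbut-1-yne (DBU, CuCl2·2H2O 1 mol%, MeCN, 0 °C) to give 4-(2-methylbut-3-yn-2-yloxy)benzaldehyde F7. Semi-hydrogenation (H2, Lindlar catalyst: Pd on CaCO3 poisoned with Pb(OAc)2, quinoline, EtOAc) gives 4-(2-methylbut-3-en-2-yloxy)benzaldehyde F8. Aromatic Claisen rearrangement in N,N-diethylaniline at about 130 to 190 °C moves the allyl unit to the ortho carbon with allylic transposition and returns 15.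

Further compounds
F1 | step 9 | 4-(methoxymethoxy)-3-(3-methylbut-2-enyl)benzaldehyde | CC(C)=CCc1cc(C=O)ccc1OCOC
F2 | step 9 | (E)-1-[2,4-bis(methoxymethoxy)-5-(3-methylbut-2-enyl)phenyl]-3-[4-(methoxymethoxy)-3-(3-methylbut-2-enyl)phenyl]prop-2-en-1-one | CC(C)=CCc1cc(/C=C/C(=O)c2cc(CC=C(C)C)c(OCOC)cc2OCOC)ccc1OCOC
F3 | step 9 | 1-[2,4-bis(methoxymethoxy)-5-(3-methylbut-2-enyl)phenyl]-3-[4-(methoxymethoxy)-3-(3-methylbut-2-enyl)phenyl]propan-1-one | CC(C)=CCc1cc(CCC(=O)c2cc(CC=C(C)C)c(OCOC)cc2OCOC)ccc1OCOC
F4 | step 9 | potassium (Z)-1-[2,4-bis(methoxymethoxy)-5-(3-methylbut-2-enyl)phenyl]-3-[4-(methoxymethoxy)-3-(3-methylbut-2-enyl)phenyl]prop-1-en-1-olate | CC(C)=CCc1cc(C/C=C(\O[K])c2cc(CC=C(C)C)c(OCOC)cc2OCOC)ccc1OCOC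
F5 | step 9 | (2R)-1-[2,4-bis(methoxymethoxy)-5-(3-methylbut-2-enyl)phenyl]-2-hydroxy-3-[4-(methoxymethoxy)-3-(3-methylbut-2-enyl)phenyl]propan-1-one | CC(C)=CCc1cc(C[C@@H](O)C(=O)c2cc(CC=C(C)C)c(OCOC)cc2OCOC)ccc1OCOC
F6 | step 6 | (E)-3-(dimethylamino)-1-[5-(3-methylbut-2-enyl)-2,4-bis(triisopropylsilyloxy)phenyl]prop-2-en-1-one | CN(C)/C=C/C(=O)c1cc(CC=C(C)C)c(O[Si](C(C)C)(C(C)C)C(C)C)cc1O[Si](C(C)C)(C(C)C)C(C)C
F7 | step 7 | 4-(2-methylbut-3-yn-2-yloxy)benzaldehyde | C#CC(C)(C)Oc1ccc(C=O)cc1
F8 | step 7 | 4-(2-methylbut-3-en-2-yloxy)benzaldehyde | C=CC(C)(C)Oc1ccc(C=O)cc1
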